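**Retrosynthetic overview**

1. The target 17 is the C2 acetate of a 2-hydroxy-3,6-diaryl-1,4-benzoquinone (ring numbered C1 = carbonyl next to C2–OAc, C3 = aryl, C4 = carbonyl, C5 = H, C6 = aryl). Late disconnections are the two aryl tert-butyl ethers, the acetate, and quinone to 4-methoxyphenol 13.
2. The central ring of 13 is cut into three components: styryl(methoxy)carbene chromium complex 5 (C4, C5, C6), one of its CO ligands (C1) and aryl siloxyalkyne 11 (C2, C3). A Dötz benzannulation should make C3–C4, C1–C6 and C1–C2 in one operation.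
3. The enabling feature is the para pair of oxygen-bearing ring carbons C1/C4 (a hydroquinone monoether after reduction, the product pattern of a carbene/CO/alkyne benzannulation). The C2–O bond makes C2–C3 an ynol ether, whose polarity and bulky silyl group should fix the orientation so that the aryl rings end para (C3, C6).
4. Complex 5 comes from Cr(CO)6 and 4-tert-butoxybenzaldehyde; alkyne 11 comes from 1-bromo-4-tert-butoxybenzene by Sonogashira coupling, acetylide oxidation and O-silylation.
5. Ring order: both aryl rings are bought; the only ring made is the six-membered quinone carbocycle, in step 5.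

Key step: step 5

Remark: the target has no stereocentre and is achiral, so the route needs no stereocontrol; the only stereochemical element on the way is the E alkene of 5, which is consumed in step 5.

**Step 1**
Reactants: 1 chromium hexacarbonyl
Product: 3 pentacarbonyl(1-methoxyethylidene)chromium(0), via lithium acetylpentacarbonylchromate 2 (not isolated)
Conditions: MeLi, Et2O, 0 °C to rt; then Me3OBF4, CH2Cl2/H2O, 0 °C
Reagents that add atoms: methyllithium [Li]C; trimethyloxonium tetrafluoroborate C[O+](C)C.F[B-](F)(F)F
Why: Fischer carbene synthesis, in which methyllithium adds to a CO ligand and the resulting acyl chromate is O-methylated by the oxonium salt.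

**Step 2**
Reactants: 3 pentacarbonyl(1-methoxyethylidene)chromium(0); 4 4-tert-butoxybenzaldehyde
Product: 5 pentacarbonyl[(2E)-3-(4-tert-butoxyphenyl)-1-methoxyprop-2-en-1-ylidene]chromium(0)
Conditions: Et3N, TMSCl, Et2O, rt
Reagents that add atoms: none
Why: Aldol condensation of the strongly C–H acidic methyl group of the Fischer carbene complex with a non-enolisable aldehyde, the elimination giving the conjugated E alkene.

**Step 3**
Reactants: 6 1-bromo-4-tert-butoxybenzene; 7 ethynyltrimethylsilane
Product: 9 1-tert-butoxy-4-ethynylbenzene, via trimethylsilyl alkyne 8 (not isolated)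
Conditions: Pd(PhCN)2Cl2 (cat.), P(t-Bu)3 (cat.), CuI (cat.), i-Pr2NH, dioxane, rt; then K2CO3 (cat.), MeOH, rt
Reagents that add atoms: none
Why: Sonogashira coupling of the electron-rich aryl bromide under bulky-phosphine catalysis, followed by methanolytic cleavage of the alkynyl C–Si bond.

**Step 4**
Reactants: 9 1-tert-butoxy-4-ethynylbenzene
Product: 11 {[(4-tert-butoxyphenyl)ethynyl]oxy}tri(propan-2-yl)silane, via lithium ynolate 10 (not isolated)
Conditions: LiHMDS (2 equiv), THF, −78 °C; t-BuOOH (1 equiv), −78 to 0 °C; then TIPSOTf, −78 °C to rt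
Reagents that add atoms: tert-butyl hydroperoxide CC(C)(C)OO; triisopropylsilyl trifluoromethanesulfonate CC(C)[Si](OS(=O)(=O)C(F)(F)F)(C(C)C)C(C)C
Why: Electrophilic oxygen transfer from lithium tert-butyl peroxide to the lithium acetylide should give the ynolate, which the bulky silyl triflate traps on oxygen as the siloxyalkyne.

**Step 5**
Reactants: 5 pentacarbonyl[(2E)-3-(4-tert-butoxyphenyl)-1-methoxyprop-2-en-1-ylidene]chromium(0); 11 {[(4-tert-butoxyphenyl)ethynyl]oxy}tri(propan-2-yl)silane
Product: 13 3,6-bis(4-tert-butoxyphenyl)-4-methoxy-2-{[tri(propan-2-yl)silyl]oxy}phenol, via tricarbonylchromium arene complex 12 (not isolated)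
Conditions: THF (0.05 M), 50 °C, Ar; then air, light, Et2O, rt
Reagents that add atoms: none
Why: Proposed new method: thermal loss of one CO from 5 opens a site for 11, whose nucleophilic aryl-bearing carbon bonds to the electrophilic carbene carbon (C3–C4) while the siloxy-bearing carbon becomes the new chromium carbene carbon; CO insertion there gives a chromium-bound dienylketene (C1–C2), and the ketene carbon C1 then closes onto the styryl β-carbon C6 before tautomerisation to the phenol. The closest known reaction type is the Dötz benzannulation of alkenyl(methoxy)carbene chromium complexes with internal alkynes, and the closest precedent for the alkyne is the use of 1-siloxyalkynes as two-carbon partners of vinylketenes in the Danheiser benzannulation; a siloxyalkyne in the chromium reaction is the untested element. The one ring formed, the six-membered carbocycle, is closed by 6π-electrocyclisation of the dienylketene, a formal [3+2+1] assembly of carbene ligand, alkyne and CO. No stereocentre is created, and the E geometry of the styryl unit only places hydrogen rather than aryl inside the cyclising termini. The step needs one regiochemical outcome, siloxy carbon next to the CO-derived carbon and aryl carbon next to the methoxy-bearing carbon, which should be secured by the ynol ether polarisation (the sense in which ynamines insert into Fischer carbenes) and by the bulk of OSi(i-Pr)3, which takes the large-substituent position next to chromium. Phenol formation over cyclobutenone or furan products should be favoured by the alkenyl complex, THF and the moderate temperature.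

**Step 6**
Reactants: 13 3,6-bis(4-tert-butoxyphenyl)-4-methoxy-2-{[tri(propan-2-yl)silyl]oxy}phenol
Product: 15 3,6-bis(4-tert-butoxyphenyl)-2-hydroxycyclohexa-2,5-diene-1,4-dione, via silyloxyquinone 14 (not isolated)
Conditions: CAN, MeCN/H2O, 0 °C; then NaOH (aq), THF, 0 °C; HCl work-up
Reagents that add atoms: water O
Why: Ceric ammonium nitrate should oxidatively demethylate the 4-methoxyphenol to the para-quinone (water adds at C4, methanol leaves), and hydroxide then cleaves the silyl vinylogous ester to the stable quinonolate, protonated on work-up.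

**Step 7**
Reactants: 15 3,6-bis(4-tert-butoxyphenyl)-2-hydroxycyclohexa-2,5-diene-1,4-dione
Product: 16 2-acetoxy-3,6-bis(4-tert-butoxyphenyl)-1,4-benzoquinone
Conditions: Ac2O, pyridine, CH2Cl2, 0 °C
Reagents that add atoms: acetic anhydride CC(=O)OC(C)=O
Why: O-acylation of the only free hydroxyl, the acidic hydroxyquinone OH (a vinylogous carboxylic acid), with acetic anhydride and pyridine.

**Step 8**
Reactants: 16 2-acetoxy-3,6-bis(4-tert-butoxyphenyl)-1,4-benzoquinone
Product: 17 Neonambiquinone A (2-acetoxy-3,6-bis(4-hydroxyphenyl)-1,4-benzoquinone)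
Conditions: TFA/CH2Cl2 (1:4), 0 °C to rt
Reagents that add atoms: none
Why: Acidolysis of the two aryl tert-butyl ethers with loss of isobutene, under anhydrous non-nucleophilic conditions that should leave the quinone and the enol acetate untouched.

**Compound list**

1 | chromium hexacarbonyl | O=C=[Cr](=C=O)(=C=O)(=C=O)(=C=O)=C=O | starting material
2 | lithium acetylpentacarbonylchromate | [Li+].CC(=O)[Cr-](=C=O)(=C=O)(=C=O)(=C=O)=C=O | intermediate
3 | pentacarbonyl(1-methoxyethylidene)chromium(0) | COC(C)=[Cr](=C=O)(=C=O)(=C=O)(=C=O)=C=O | intermediate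
4 | 4-tert-butoxybenzaldehyde | CC(C)(C)Oc1ccc(C=O)cc1 | starting material
5 | pentacarbonyl[(2E)-3-(4-tert-butoxyphenyl)-1-methoxyprop-2-en-1-ylidene]chromium(0) | COC(/C=C/c1ccc(OC(C)(C)C)cc1)=[Cr](=C=O)(=C=O)(=C=O)(=C=O)=C=O | intermediate
6 | 1-bromo-4-tert-butoxybenzene | CC(C)(C)Oc1ccc(Br)cc1 | starting material
7 | ethynyltrimethylsilane | C#C[Si](C)(C)C | starting material
8 | [(4-tert-butoxyphenyl)ethynyl]trimethylsilane | CC(C)(C)Oc1ccc(C#C[Si](C)(C)C)cc1 | intermediate
9 | 1-tert-butoxy-4-ethynylbenzene | C#Cc1ccc(OC(C)(C)C)cc1 | intermediate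
10 | lithium 2-(4-tert-butoxyphenyl)ethyn-1-olate | [Li+].[O-]C#Cc1ccc(OC(C)(C)C)cc1 | intermediate
11 | {[(4-tert-butoxyphenyl)ethynyl]oxy}tri(propan-2-yl)silane | CC(C)[Si](OC#Cc1ccc(OC(C)(C)C)cc1)(C(C)C)C(C)C | intermediate
12 | tricarbonylchromium η6-complex of phenol 13 (written as arene plus Cr(CO)3 fragment) | COc1cc(-c2ccc(OC(C)(C)C)cc2)c(O)c(O[Si](C(C)C)(C(C)C)C(C)C)c1-c1ccc(OC(C)(C)C)cc1.O=C=[Cr](=C=O)=C=O | intermediate
13 | 3,6-bis(4-tert-butoxyphenyl)-4-methoxy-2-{[tri(propan-2-yl)silyl]oxy}phenol | COc1cc(-c2ccc(OC(C)(C)C)cc2)c(O)c(O[Si](C(C)C)(C(C)C)C(C)C)c1-c1ccc(OC(C)(C)C)cc1 | intermediate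
14 | 3,6-bis(4-tert-butoxyphenyl)-2-{[tri(propan-2-yl)silyl]oxy}cyclohexa-2,5-diene-1,4-dione | CC(C)[Si](OC1=C(c2ccc(OC(C)(C)C)cc2)C(=O)C=C(c2ccc(OC(C)(C)C)cc2)C1=O)(C(C)C)C(C)C | intermediate
15 | 3,6-bis(4-tert-butoxyphenyl)-2-hydroxycyclohexa-2,5-diene-1,4-dione | OC1=C(c2ccc(OC(C)(C)C)cc2)C(=O)C=C(c2ccc(OC(C)(C)C)cc2)C1=O | intermediate
16 | 2-acetoxy-3,6-bis(4-tert-butoxyphenyl)-1,4-benzoquinone | CC(=O)OC1=C(c2ccc(OC(C)(C)C)cc2)C(=O)C=C(c2ccc(OC(C)(C)C)cc2)C1=O | intermediate
17 | Neonambiquinone A | CC(=O)OC1=C(c2ccc(O)cc2)C(=O)C=C(c2ccc(O)cc2)C1=O | target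

**Totals**

Total step count: 8. Longest linear sequence: 6 steps (steps 3, 4, 5, 6, 7, 8 from 6, or equally steps 1, 2, 5, 6, 7, 8 from 1).

**Three steps most likely to fail**

1. Step 5 (Proposed new method). The alkyne insertion may stop at an oxygen-stabilised vinylcarbene that does not take up CO, may occur with the opposite orientation, or may divert to cyclobutenone formation. The fallback uses known chemistry throughout, sets out from 6 and comes back to the route at 15. Twofold Suzuki–Miyaura coupling of 6 with commercial (2,5-dimethoxy-1,4-phenylene)diboronic acid (Pd(dppf)Cl2, K2CO3, dioxane/H2O, 90 °C) should give 2,5-bis(4-tert-butoxyphenyl)-1,4-dimethoxybenzene F1. CAN oxidation (MeCN/H2O, 0 °C) should give 2,5-bis(4-tert-butoxyphenyl)-1,4-benzoquinone F2. Nucleophilic epoxidation of one of its two equivalent ring C=C bonds (30% H2O2, Na2CO3, THF/MeOH, 0 °C) should give the racemic mono-epoxide F3. Acid-induced epoxide opening with loss of the ring C–H (cat. TsOH, CH2Cl2, rt; the classical hydroxylation of a quinone through its epoxide, run with a mild acid to spare the tert-butyl ethers) should give 15, after which steps 7 and 8 follow unchanged.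

2. Step 4. Oxygen transfer from the peroxide to the aryl acetylide may be incomplete, and the ynolate may be silylated on carbon to a silylketene instead of on oxygen. The fallback is a Kowalski ester homologation that sets out from 6 and comes back at ynolate 10, which is silylated with TIPSOTf to 11 as before. Bromine–lithium exchange of 6 (n-BuLi, THF, −78 °C) and quench with ethyl chloroformate should give ethyl 4-tert-butoxybenzoate F4. Addition of LiCHBr2 (CH2Br2, LiTMP, THF, −78 °C) should give the lithium enolate of the α,α-dibromo ketone, lithium 2,2-dibromo-1-(4-tert-butoxyphenyl)ethen-1-olate F5. n-BuLi (−78 °C to rt) should then trigger bromine–lithium exchange and 1,2-aryl shift to ynolate 10.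

3. Step 8. Acidolysis may also cleave or transfer the labile enol acetate, and tert-butyl cations may alkylate the liberated phenol rings. The fallback reverses the order of the last two operations, sets out from 15 and comes back at 17. TFA/CH2Cl2 on 15, where no acetate is at risk, should give 2-hydroxy-3,6-bis(4-hydroxyphenyl)-1,4-benzoquinone F6. The hydroxyquinone OH is a vinylogous carboxylic acid, several pKa units more acidic than the phenols, and should be acetylated selectively as its mono-anion (NaHCO3 1 equiv, Ac2O 1.1 equiv, acetone/H2O, 0 °C) to give 17.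

**Further compounds**

F1 | step 5 | 2,5-bis(4-tert-butoxyphenyl)-1,4-dimethoxybenzene | COc1cc(-c2ccc(OC(C)(C)C)cc2)c(OC)cc1-c1ccc(OC(C)(C)C)cc1
F2 | step 5 | 2,5-bis(4-tert-butoxyphenyl)cyclohexa-2,5-diene-1,4-dione | O=C1C=C(c2ccc(OC(C)(C)C)cc2)C(=O)C=C1c1ccc(OC(C)(C)C)cc1
F3 | step 5 | rac-1,4-bis(4-tert-butoxyphenyl)-7-oxabicyclo[4.1.0]hept-3-ene-2,5-dione | O=C1C=C(c2ccc(OC(C)(C)C)cc2)C(=O)C2OC12c1ccc(OC(C)(C)C)cc1
F4 | step 4 | ethyl 4-tert-butoxybenzoate | CCOC(=O)c1ccc(OC(C)(C)C)cc1
F5 | step 4 | lithium 2,2-dibromo-1-(4-tert-butoxyphenyl)ethen-1-olate | [Li+].[O-]C(=C(Br)Br)c1ccc(OC(C)(C)C)cc1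
F6 | step 8 | 2-hydroxy-3,6-bis(4-hydroxyphenyl)cyclohexa-2,5-diene-1,4-dione | OC1=C(c2ccc(O)cc2)C(=O)C=C(c2ccc(O)cc2)C1=O
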